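**Retrosynthetic overview**

1. The C40 skeleton is cut into a ring-A C15 dienal (C1–C11), the C10 trienedial (C12–C12′) and an acetylenic ring-B C15 phosphonium salt (C11′–C1′); two Wittig olefinations (C11′=C12′, then C11=C12) build the polyene last.
2. Ring B is not built: it comes preformed from (4R,6R)-actinol (3′R) by enol triflate formation and Sonogashira coupling with a C6 enynol.
3. Ring A is the only ring formed. It is closed between the gem-dimethyl carbon C1 and the carbinol carbon C6 of an acyclic dienone in which C6 is the α-carbon of a chiral butane-2,3-diacetal glycolate lactone; that dienone comes from the lactone and an ynenone by Michael addition.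
4. Enabling feature: ring A is a 4-oxygenated isophorone. At the ketone level the C3 oxygen is β to C1 (through C2) and vinylogously γ to C6 (through C4=C5), so C3=O makes C1 an acceptor and H6 acidic, and C1–C6 form a 3-oxidohexatriene; O6 and C7 are tied back as a lactone that acidifies H6 and carries the stereocontrol.
5. After ring closure: diacetal removal, reagent-controlled reduction of C3=O (3S, cis to 6-OH), then C7 ester → aldehyde → C7=C8 by Horner–Wadsworth–Emmons olefination.

Key step: step 7

Remark on the chemistry: carotenoid numbering is used with ring A (the 3,6-diol ring) unprimed; the SMILES is read as 3S,6R,3′R with the two ring-A hydroxyls cis; (4R,6R)-actinol, the C10 dialdehyde and the C5 cyano-phosphonate are taken as purchasable.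

**Route**

Step 1
Reactants: 1 (R)-3-chloropropane-1,2-diol; 2 butane-2,3-dione
Product: 3 (2R,5R,6R)-2-(chloromethyl)-5,6-dimethoxy-5,6-dimethyl-1,4-dioxane
Conditions: HC(OMe)3, camphorsulfonic acid (cat.), MeOH, reflux
Reagents that add atoms: trimethyl orthoformate, COC(OC)OC
Why: Thermodynamically controlled butane-2,3-diacetal formation (acid-catalysed ketalisation) should place both methoxy groups axial (anomeric effect) and the chloromethyl group equatorial, so the single stereocentre of 1 fixes both ketal carbons as R.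

Step 2
Reactants: 3 chloromethyl diacetal
Product: 4 (5R,6R)-5,6-dimethoxy-5,6-dimethyl-2-methylidene-1,4-dioxane
Conditions: KOtBu, THF, reflux
Reagents that add atoms: none
Why: E2 dehydrochlorination of the β-chloro ether gives the exocyclic enol ether without touching the ketal stereocentres.

Step 3
Reactants: 4 exocyclic enol ether
Product: 5 (5R,6R)-5,6-dimethoxy-5,6-dimethyl-1,4-dioxan-2-one
Conditions: O3, CH2Cl2, −78 °C; then Me2S
Reagents that add atoms: ozone, [O-][O+]=O
Why: Ozonolysis of the electron-rich enol ether double bond with reductive work-up leaves the lactone carbonyl and releases formaldehyde.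

Step 4
Reactants: 6 3-methylbut-2-enal; 7 prop-1-yn-1-ylmagnesium bromide
Product: 8 2-methylhept-2-en-5-yn-4-ol (racemic)
Conditions: THF, 0 °C; aq. NH4Cl
Reagents that add atoms: none
Why: 1,2-Addition of an alkynyl Grignard reagent to the enal; the racemic carbinol centre is removed in step 5.

Step 5
Reactants: 8 enynol
Product: 9 2-methylhept-2-en-5-yn-4-one
Conditions: MnO2, CH2Cl2, rt
Reagents that add atoms: none
Why: MnO2 oxidation of an allylic and propargylic alcohol gives the cross-conjugated ynenone.

Step 6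
Reactants: 5 glycolate lactone; 9 ynenone
Product: 10 (3S,5R,6R)-5,6-dimethoxy-5,6-dimethyl-3-[(2E)-6-methyl-4-oxohepta-2,5-dien-2-yl]-1,4-dioxan-2-one
Conditions: LiN(SiMe3)2, THF, −78 °C; then 9, −78 → −20 °C; AcOH, −78 °C
Reagents that add atoms: none
Why: Michael addition of the lactone enolate to the alkynone β-carbon (C5), followed by proton shift to the doubly stabilised vinylogous β-dicarbonyl anion as thermodynamic sink (a 1,2-adduct should revert by retro-aldol), is expected to form C5–C6 trans to the 1,3-related axial methoxy group; the C6 configuration and the C4=C5 geometry are erased in step 7, so isomer mixtures are tolerated.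

Step 7
Reactants: 10 acyclic dienone lactone
Product: 12 (2R,3R,6R)-2,3-dimethoxy-2,3,7,11,11-pentamethyl-1,4-dioxaspiro[5.5]undec-7-ene-5,9-dione, via 3-oxidohexatriene enolate 11 (not isolated)
Conditions: DBU (0.2 equiv), MeCN, 25 → 50 °C
Reagents that add atoms: none
Why: DBU should reversibly remove H6, the one hydrogen that is both α to the lactone carbonyl and vinylogously γ to the C3 ketone, to give 11, in which C1=C2–C3(O−)=C4–C5=C6 is a 3-oxidohexatriene; C6 then bonds to C1 and proton return at C2 gives enone 12 and frees the base. The closest known reactions are the base-mediated cyclisation of phorone to isophorone and the diastereoselective alkylations and Michael additions of this diacetal glycolate enolate, including those that form fully substituted carbons. Ring A closes in the 6-endo-trig mode of an intramolecular vinylogous Michael addition, equivalently a thermal disrotatory 6π electrocyclisation of the oxidotriene. The new stereocentre C6 is set by the diacetal: C1 should attack planar C6 on the face opposite the axial methoxy group of the neighbouring ketal carbon (1,3-related through the ring oxygen), which places C1 equatorial on the dioxanone and gives 6R; C1 carries two methyls and is not stereogenic. The step needs site selectivity among the γ-hydrogens (H6 against the C5 and C1 methyl hydrogens), secured by the extra lactone activation of H6 and by the fact that only the C6-to-C1 closure gives a six-membered ring. It also needs the equilibrium on the ring side, secured by catalytic base so that the neutral σ-for-π isomerisation, not the more stabilised open anion, decides the outcome.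

Step 8
Reactants: 12 spiro enone lactone
Product: 13 methyl (1R)-1-hydroxy-2,6,6-trimethyl-4-oxocyclohex-2-ene-1-carboxylate
Conditions: HCl (1.25 M in MeOH), rt
Reagents that add atoms: methanol, CO
Why: Acid-catalysed methanolysis (transketalisation and transesterification) removes the diacetal and gives the α-hydroxy methyl ester; the tertiary carbinol, γ to the enone, should not ionise and C6 is untouched.

Step 9
Reactants: 13 hydroxy keto ester
Product: 14 methyl (1R,4S)-1,4-dihydroxy-2,6,6-trimethylcyclohex-2-ene-1-carboxylate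
Conditions: (R)-2-methyl-CBS-oxazaborolidine (0.2 equiv), catecholborane (2.5 equiv), toluene, −78 °C; aq. NaOH
Reagents that add atoms: none
Why: Corey–Bakshi–Shibata 1,2-reduction of the enone, with the ring alkene as the large group, should let the (R)-catalyst deliver hydride to the face that gives the 4S carbinol (carotenoid C3, cis to the C6 hydroxyl); the tertiary hydroxyl can at most form a hydride-free catechol borate and so cannot direct delivery from the wrong face.

Step 10
Reactants: 14 diol ester
Product: 15 methyl (1R,4S)-2,6,6-trimethyl-1,4-bis[(triethylsilyl)oxy]cyclohex-2-ene-1-carboxylate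
Conditions: Et3SiOTf (2.5 equiv), 2,6-lutidine, CH2Cl2, −78 → 0 °C
Reagents that add atoms: triethylsilyl trifluoromethanesulfonate, CC[Si](CC)(CC)OS(=O)(=O)C(F)(F)F
Why: Silyl triflate silylation protects both the secondary and the hindered tertiary hydroxyl as triethylsilyl ethers.

Step 11
Reactants: 15 bis-silyl ester
Product: 16 (1R,4S)-2,6,6-trimethyl-1,4-bis[(triethylsilyl)oxy]cyclohex-2-ene-1-carbaldehyde
Conditions: iBu2AlH (1.2 equiv), CH2Cl2, −78 °C; aq. potassium sodium tartrate
Reagents that add atoms: none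
Why: Partial hydride reduction of the α-silyloxy ester should stop at the aldehyde because the hindered aluminium hemiacetal is stable at −78 °C.

Step 12
Reactants: 16 ring-A aldehyde; 17 diethyl [(2E)-3-cyano-2-methylprop-2-en-1-yl]phosphonate
Product: 18 (2E,4E)-3-methyl-5-{(1R,4S)-2,6,6-trimethyl-1,4-bis[(triethylsilyl)oxy]cyclohex-2-en-1-yl}penta-2,4-dienenitrile
Conditions: NaH, THF, 0 °C → rt
Reagents that add atoms: none
Why: Horner–Wadsworth–Emmons olefination of the non-enolisable aldehyde with the vinylogous C5 phosphonate should form C7=C8 with E geometry and bring in C8–C11; any 9Z isomer is separated or equilibrated with the final polyene.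

Step 13
Reactants: 18 C15 nitrile
Product: 19 (2E,4E)-3-methyl-5-{(1R,4S)-2,6,6-trimethyl-1,4-bis[(triethylsilyl)oxy]cyclohex-2-en-1-yl}penta-2,4-dienal
Conditions: iBu2AlH, toluene, −78 °C; then wet silica gel, 0 °C
Reagents that add atoms: water, O
Why: Hydride reduction of the conjugated nitrile to the N-aluminio imine and mild hydrolysis should give the dienal without loss of the silyl ethers.

Step 14
Reactants: 20 (4R,6R)-4-hydroxy-2,2,6-trimethylcyclohexan-1-one (actinol)
Product: 21 (4R,6R)-4-[(tert-butyldiphenylsilyl)oxy]-2,2,6-trimethylcyclohexan-1-one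
Conditions: tBuPh2SiCl, imidazole, DMF, rt
Reagents that add atoms: tert-butyl(chloro)diphenylsilane, CC(C)(C)[Si](Cl)(c1ccccc1)c1ccccc1
Why: Silylation of the secondary alcohol gives an acid-stable ether that should survive both later phosphonium salt formations.

Step 15
Reactants: 21 silylated actinol
Product: 22 (4R)-4-[(tert-butyldiphenylsilyl)oxy]-2,6,6-trimethylcyclohex-1-en-1-yl trifluoromethanesulfonate
Conditions: LiN(iPr)2, THF, −78 → 0 °C; then PhNTf2
Reagents that add atoms: N-phenylbis(trifluoromethanesulfonimide), O=S(=O)(N(c1ccccc1)S(=O)(=O)C(F)(F)F)C(F)(F)F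
Why: The ketone has a single α-hydrogen, so enolisation and O-triflation should give the tetrasubstituted enol triflate regiospecifically; the carbinol stereocentre is remote.

Step 16
Reactants: 22 enol triflate; 23 (2E)-3-methylpent-2-en-4-yn-1-ol
Product: 24 (2E)-5-{(4R)-4-[(tert-butyldiphenylsilyl)oxy]-2,6,6-trimethylcyclohex-1-en-1-yl}-3-methylpent-2-en-4-yn-1-ol
Conditions: Pd(PPh3)4 (5 mol %), CuI (10 mol %), iPr2NH, DMF, 40 °C
Reagents that add atoms: none
Why: Sonogashira coupling of the enol triflate with the terminal alkyne forms the C6′–C7′ bond and installs the 7′,8′ triple bond with the 9′E alkene already in place.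

Step 17
Reactants: 24 ring-B C15 alcohol
Product: 25 [(2E)-5-{(4R)-4-[(tert-butyldiphenylsilyl)oxy]-2,6,6-trimethylcyclohex-1-en-1-yl}-3-methylpent-2-en-4-yn-1-yl]triphenylphosphonium bromide
Conditions: PPh3·HBr, CH2Cl2, rt
Reagents that add atoms: triphenylphosphine hydrobromide, [Br-].[PH+](c1ccccc1)(c1ccccc1)c1ccccc1
Why: Acid-mediated substitution of the primary allylic alcohol by triphenylphosphine should give the C15 phosphonium salt, as is usual for carotenoid end groups.

Step 18
Reactants: 25 C15 phosphonium salt; 26 (2E,4E,6E)-2,7-dimethylocta-2,4,6-trienedial (3 equiv)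
Product: 27 (2E,4E,6E,8E,10E)-13-{(4R)-4-[(tert-butyldiphenylsilyl)oxy]-2,6,6-trimethylcyclohex-1-en-1-yl}-2,7,11-trimethyltrideca-2,4,6,8,10-pentaen-12-ynal
Conditions: NaOMe, CH2Cl2/MeOH, 0 °C → rt; then heptane, 80 °C
Reagents that add atoms: none
Why: Wittig olefination of one aldehyde group of the symmetrical dialdehyde (used in excess) forms C11′=C12′; the E/Z mixture usual for semi-stabilised ylides should equilibrate thermally to the E isomer.

Step 19
Reactants: 27 C25 aldehyde
Product: 28 the corresponding C25 primary alcohol (all-E pentaenynol)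
Conditions: NaBH4, MeOH/THF, 0 °C
Reagents that add atoms: none
Why: Borohydride 1,2-reduction of the polyenal gives the allylic alcohol without touching the polyene or alkyne.

Step 20
Reactants: 28 C25 alcohol
Product: 29 the corresponding C25 triphenylphosphonium bromide
Conditions: PPh3·HBr, CH2Cl2/MeOH, 0 °C → rt
Reagents that add atoms: triphenylphosphine hydrobromide, [Br-].[PH+](c1ccccc1)(c1ccccc1)c1ccccc1
Why: Same acid-mediated phosphonium salt formation as in step 17, here on a polyenylic alcohol.

Step 21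
Reactants: 29 C25 phosphonium salt; 19 ring-A C15 dienal
Product: 30 tris-silyl ether of the target (3,6-bis-triethylsilyl, 3′-tert-butyldiphenylsilyl)
Conditions: NaN(SiMe3)2, THF, −78 → 0 °C; then heptane, 80 °C, dark, argon
Reagents that add atoms: none
Why: Wittig olefination forms C11=C12 and joins the two halves; thermal equilibration should convert Z isomers at the new bond to the all-E polyene.

Step 22
Reactants: 30 tris-silyl ether
Product: 31 target CNP0113828.1
Conditions: Bu4NF, THF, 0 °C → rt
Reagents that add atoms: none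
Why: Fluoride-mediated desilylation removes all three silyl ethers under non-acidic conditions that should spare the tertiary bis-allylic alcohol and the polyene.

**Compound list**

1 | (R)-3-chloropropane-1,2-diol | OC[C@@H](O)CCl | starting material
2 | butane-2,3-dione | CC(=O)C(C)=O | starting material
3 | (2R,5R,6R)-2-(chloromethyl)-5,6-dimethoxy-5,6-dimethyl-1,4-dioxane | ClC[C@H]1CO[C@@](C)(OC)[C@](C)(OC)O1 | intermediate
4 | (5R,6R)-5,6-dimethoxy-5,6-dimethyl-2-methylidene-1,4-dioxane | C=C1CO[C@@](C)(OC)[C@](C)(OC)O1 | intermediate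
5 | (5R,6R)-5,6-dimethoxy-5,6-dimethyl-1,4-dioxan-2-one | O=C1CO[C@@](C)(OC)[C@](C)(OC)O1 | intermediate
6 | 3-methylbut-2-enal | CC(C)=CC=O | starting material
7 | prop-1-yn-1-ylmagnesium bromide | CC#C[Mg]Br | starting material
8 | 2-methylhept-2-en-5-yn-4-ol (racemic) | CC#CC(O)C=C(C)C | intermediate
9 | 2-methylhept-2-en-5-yn-4-one | CC#CC(=O)C=C(C)C | intermediate
10 | (3S,5R,6R)-5,6-dimethoxy-5,6-dimethyl-3-[(2E)-6-methyl-4-oxohepta-2,5-dien-2-yl]-1,4-dioxan-2-one | CC(C)=CC(=O)/C=C(\C)[C@@H]1O[C@@](C)(OC)[C@](C)(OC)OC1=O | intermediate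
11 | 3-oxidohexatriene enolate, conjugate base of 10 (DBU-H+ counter-ion) | CC(C)=CC([O-])=CC(C)=C1O[C@@](C)(OC)[C@](C)(OC)OC1=O | intermediate
12 | (2R,3R,6R)-2,3-dimethoxy-2,3,7,11,11-pentamethyl-1,4-dioxaspiro[5.5]undec-7-ene-5,9-dione | CC1=CC(=O)CC(C)(C)[C@@]12O[C@@](C)(OC)[C@](C)(OC)OC2=O | intermediate
13 | methyl (1R)-1-hydroxy-2,6,6-trimethyl-4-oxocyclohex-2-ene-1-carboxylate | CC1=CC(=O)CC(C)(C)[C@]1(O)C(=O)OC | intermediate
14 | methyl (1R,4S)-1,4-dihydroxy-2,6,6-trimethylcyclohex-2-ene-1-carboxylate | CC1=C[C@@H](O)CC(C)(C)[C@]1(O)C(=O)OC | intermediate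
15 | methyl (1R,4S)-2,6,6-trimethyl-1,4-bis[(triethylsilyl)oxy]cyclohex-2-ene-1-carboxylate | CC1=C[C@@H](O[Si](CC)(CC)CC)CC(C)(C)[C@]1(O[Si](CC)(CC)CC)C(=O)OC | intermediate
16 | (1R,4S)-2,6,6-trimethyl-1,4-bis[(triethylsilyl)oxy]cyclohex-2-ene-1-carbaldehyde | CC1=C[C@@H](O[Si](CC)(CC)CC)CC(C)(C)[C@]1(O[Si](CC)(CC)CC)C=O | intermediate
17 | diethyl [(2E)-3-cyano-2-methylprop-2-en-1-yl]phosphonate | CCOP(=O)(OCC)C/C(C)=C/C#N | starting material
18 | (2E,4E)-3-methyl-5-{(1R,4S)-2,6,6-trimethyl-1,4-bis[(triethylsilyl)oxy]cyclohex-2-en-1-yl}penta-2,4-dienenitrile | CC1=C[C@@H](O[Si](CC)(CC)CC)CC(C)(C)[C@]1(O[Si](CC)(CC)CC)/C=C/C(C)=C/C#N | intermediate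
19 | (2E,4E)-3-methyl-5-{(1R,4S)-2,6,6-trimethyl-1,4-bis[(triethylsilyl)oxy]cyclohex-2-en-1-yl}penta-2,4-dienal | CC1=C[C@@H](O[Si](CC)(CC)CC)CC(C)(C)[C@]1(O[Si](CC)(CC)CC)/C=C/C(C)=C/C=O | intermediate
20 | (4R,6R)-4-hydroxy-2,2,6-trimethylcyclohexan-1-one (actinol) | C[C@@H]1C[C@@H](O)CC(C)(C)C1=O | starting material
21 | (4R,6R)-4-[(tert-butyldiphenylsilyl)oxy]-2,2,6-trimethylcyclohexan-1-one | C[C@@H]1C[C@@H](O[Si](c2ccccc2)(c2ccccc2)C(C)(C)C)CC(C)(C)C1=O | intermediate
22 | (4R)-4-[(tert-butyldiphenylsilyl)oxy]-2,6,6-trimethylcyclohex-1-en-1-yl trifluoromethanesulfonate | O=S(=O)(OC1=C(C)C[C@@H](O[Si](c2ccccc2)(c2ccccc2)C(C)(C)C)CC1(C)C)C(F)(F)F | intermediate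
23 | (2E)-3-methylpent-2-en-4-yn-1-ol | C#C/C(C)=C/CO | starting material
24 | (2E)-5-{(4R)-4-[(tert-butyldiphenylsilyl)oxy]-2,6,6-trimethylcyclohex-1-en-1-yl}-3-methylpent-2-en-4-yn-1-ol | OC/C=C(\C)C#CC1=C(C)C[C@@H](O[Si](c2ccccc2)(c2ccccc2)C(C)(C)C)CC1(C)C | intermediate
25 | [(2E)-5-{(4R)-4-[(tert-butyldiphenylsilyl)oxy]-2,6,6-trimethylcyclohex-1-en-1-yl}-3-methylpent-2-en-4-yn-1-yl]triphenylphosphonium bromide | [Br-].c1ccc(cc1)[P+](c1ccccc1)(c1ccccc1)C/C=C(\C)C#CC1=C(C)C[C@@H](O[Si](c2ccccc2)(c2ccccc2)C(C)(C)C)CC1(C)C | intermediate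
26 | (2E,4E,6E)-2,7-dimethylocta-2,4,6-trienedial | O=C/C(C)=C/C=C/C=C(C)/C=O | starting material
27 | (2E,4E,6E,8E,10E)-13-{(4R)-4-[(tert-butyldiphenylsilyl)oxy]-2,6,6-trimethylcyclohex-1-en-1-yl}-2,7,11-trimethyltrideca-2,4,6,8,10-pentaen-12-ynal | O=C/C(C)=C/C=C/C=C(C)/C=C/C=C(\C)C#CC1=C(C)C[C@@H](O[Si](c2ccccc2)(c2ccccc2)C(C)(C)C)CC1(C)C | intermediate
28 | (2E,4E,6E,8E,10E)-13-{(4R)-4-[(tert-butyldiphenylsilyl)oxy]-2,6,6-trimethylcyclohex-1-en-1-yl}-2,7,11-trimethyltrideca-2,4,6,8,10-pentaen-12-yn-1-ol | OC/C(C)=C/C=C/C=C(C)/C=C/C=C(\C)C#CC1=C(C)C[C@@H](O[Si](c2ccccc2)(c2ccccc2)C(C)(C)C)CC1(C)C | intermediate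
29 | [(2E,4E,6E,8E,10E)-13-{(4R)-4-[(tert-butyldiphenylsilyl)oxy]-2,6,6-trimethylcyclohex-1-en-1-yl}-2,7,11-trimethyltrideca-2,4,6,8,10-pentaen-12-yn-1-yl]triphenylphosphonium bromide | [Br-].c1ccc(cc1)[P+](c1ccccc1)(c1ccccc1)C/C(C)=C/C=C/C=C(C)/C=C/C=C(\C)C#CC1=C(C)C[C@@H](O[Si](c2ccccc2)(c2ccccc2)C(C)(C)C)CC1(C)C | intermediate
30 | all-E target protected as 3,6-bis(triethylsilyl) and 3′-(tert-butyldiphenylsilyl) ether | CC1=C[C@@H](O[Si](CC)(CC)CC)CC(C)(C)[C@]1(O[Si](CC)(CC)CC)/C=C/C(C)=C/C=C/C(C)=C/C=C/C=C(C)/C=C/C=C(\C)C#CC1=C(C)C[C@@H](O[Si](c2ccccc2)(c2ccccc2)C(C)(C)C)CC1(C)C | intermediate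
31 | CNP0113828.1, all-E 7′,8′-didehydro carotenoid with (3S,6R)-3,6-dihydroxy ring A (4,5-ene) and (3′R)-3′-hydroxy ring B | CC1=C[C@@H](O)CC(C)(C)[C@]1(O)/C=C/C(C)=C/C=C/C(C)=C/C=C/C=C(C)/C=C/C=C(\C)C#CC1=C(C)C[C@@H](O)CC1(C)C | target

**Step count and risks**

Total step count: 22. Longest linear sequence: 13 steps (1, 2, 3, 6–13, 21, 22).

Most likely to fail, first: step 7. The ring closure may stall because the doubly stabilised open-chain anion is a weak nucleophile toward the β,β-dimethyl acceptor when two fully substituted carbons must be joined, and facial selectivity may erode if heating is needed. The fallback is a neutral pericyclic closure instead of the anionic one. It sets out from 10, which is soft-enolised (tBuMe2SiOTf, Et3N, CH2Cl2, 0 °C) to the 3-(tert-butyldimethylsilyloxy)triene F1. Thermal disrotatory 6π electrocyclisation (toluene, 110 °C) should then give the spirocyclic silyl dienol ether F2, with the diacetal again expected to direct C1 to the face away from the axial methoxy group. Desilylation (Bu4NF, AcOH, THF) returns to the route at 12.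

Second: step 6. The hard lithium enolate may add 1,2 to the ynone carbonyl, or the enolate may be quenched by proton transfer, instead of the wanted conjugate addition. The fallback replaces the metal enolate by a silyl ketene acetal in a Mukaiyama–Michael reaction. It sets out from 5, which is converted (LiN(SiMe3)2, Me3SiCl, THF, −78 °C) into the trimethylsilyl ketene acetal F3. Fluoride-catalysed addition of this to 9 (Bu4N+ Ph3SiF2−, cat., THF, −78 → 0 °C), followed by aqueous work-up, comes back to the route at 10.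

Third: step 12. Addition of the phosphonate anion to the neopentyl-type, α-quaternary aldehyde may be slow, so that the anion decomposes or C9=C10 isomer mixtures result. The fallback builds C7=C8 and C9=C10 separately by halo-olefination and cross-coupling. It sets out from 16, which undergoes Takai iodo-olefination (CrCl2, CHI3, THF, 0 °C) to the (E)-vinyl iodide F4. Stille coupling with (2E)-3-(tributylstannyl)but-2-en-1-ol (Pd(PPh3)4, DMF, 40 °C) should give the C15 dienol F5 with both alkene geometries defined. MnO2 oxidation (CH2Cl2, rt) comes back to the route at 19.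

Further compounds
F1 | step 7 | (5R,6R)-3-[4-(tert-butyldimethylsilyloxy)-6-methylhepta-3,5-dien-2-ylidene]-5,6-dimethoxy-5,6-dimethyl-1,4-dioxan-2-one | CC(C)=CC(O[Si](C)(C)C(C)(C)C)=CC(C)=C1O[C@@](C)(OC)[C@](C)(OC)OC1=O
F2 | step 7 | tert-butyldimethylsilyl dienol ether of 12 (9-silyloxy-1,4-dioxaspiro[5.5]undeca-7,9-dien-5-one, same configuration as 12) | CC1=CC(O[Si](C)(C)C(C)(C)C)=CC(C)(C)[C@@]12O[C@@](C)(OC)[C@](C)(OC)OC2=O
F3 | step 6 | trimethylsilyl ketene acetal of 5 | C[Si](C)(C)OC1=CO[C@@](C)(OC)[C@](C)(OC)O1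
F4 | step 12 | (E)-vinyl iodide from 16: 1-[(E)-2-iodoethenyl]-2,6,6-trimethyl-1,4-bis[(triethylsilyl)oxy]cyclohex-2-ene | CC1=C[C@@H](O[Si](CC)(CC)CC)CC(C)(C)[C@]1(O[Si](CC)(CC)CC)/C=C/I
F5 | step 12 | (2E,4E)-3-methyl-5-{(1R,4S)-2,6,6-trimethyl-1,4-bis[(triethylsilyl)oxy]cyclohex-2-en-1-yl}penta-2,4-dien-1-ol | CC1=C[C@@H](O[Si](CC)(CC)CC)CC(C)(C)[C@]1(O[Si](CC)(CC)CC)/C=C/C(C)=C/CO
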